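## Retrosynthetic overview

1. The target is (3R)-3-hydroxy-7,8-didehydro-8′-apo-β-caroten-8′-al. Carotenoid numbering is used: ring C1 (CMe2), C2 (CH2), C3 (CHOH), C4 (CH2), C5 (CMe), C6; chain C7≡C8 up to C8′HO.
2. Chain: C9′=C10′ and C11′=C12′ by Wittig reactions (three-carbon and two-carbon ylides); C11=C12 by Wittig reaction of a C15 phosphonium salt with 2,7-dimethylocta-2,4,6-trienedial; C8–C9 by Pd-catalysed addition of the ring alkyne to ethyl but-2-ynoate; C7≡C8 by Colvin homologation of the ring aldehyde.
3. Ring: the cyclohexene is made in one step from isobutene (C1, C2) and ethyl 4-methyl-2-oxo-2H-pyran-3-carboxylate (C3 to C6, the C5 methyl and C7) by an enantioselective inverse-electron-demand Diels–Alder reaction that forms C2–C3 and C1–C6.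
4. Enabling feature: the oxygen on C3 and the exocyclic carbon on C6 stand 1,4 to each other on the six-membered ring. O–C3 and C6 can therefore be tied through a carbonyl into the O–C(=O) bridge of a 2-oxabicyclo[2.2.2]oct-5-en-3-one, the cycloadduct of a 2-pyranone. The bridge is not in the target: it is opened, its carbonyl leaves as CO2, the ester carbon on C6 becomes C7, and the C4=C5 bond moves to C5=C6.
5. Ring order: pyranone ring (step 2), carbocycle as bridged bicyclic lactone (step 3), lactone bridge opened (step 4).

Key step: step 3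

Assumption: the (S,S)-ligand is taken to leave open the face that gives the (1S,4R)-adduct; if the sense is the opposite, the (R,R)-ligand is used and nothing else changes. The descriptor of the carbinol carbon changes from S (compounds 6 to 9) to R (from 10 on) only because the ranking of its ring neighbours changes when the double bond moves; no bond to this centre is broken.

## Route

Step 1
Reactants: 1 diethyl 2-(propan-2-ylidene)propanedioate; 2 N,N-dimethylformamide dimethyl acetal
Product: 3 diethyl 2-[(3E)-4-(dimethylamino)but-3-en-2-ylidene]propanedioate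
Conditions: 2 (1.5 equiv), neat, 110 °C, MeOH distilled off
Reagents that add atoms: none
Why: the γ-methyl groups of the alkylidene malonate are vinylogously C–H acidic and condense with the amide acetal (aminomethylenation, an enamine-forming condensation) to give the push–pull dienamine; no stereocentre is formed.

Step 2
Reactants: 3 diethyl 2-[(3E)-4-(dimethylamino)but-3-en-2-ylidene]propanedioate
Product: 4 ethyl 4-methyl-2-oxo-2H-pyran-3-carboxylate
Conditions: AcOH–H2O (4:1), 100 °C
Reagents that add atoms: water, O
Why: acid hydrolysis of the enamine unmasks the δ-aldehyde as its dienol, whose oxygen lactonises onto the cis ester with loss of ethanol (the usual 2-pyranone synthesis from 5-aminodienoates).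

Step 3
Reactants: 4 ethyl 4-methyl-2-oxo-2H-pyran-3-carboxylate; 5 2-methylpropene (isobutene)
Product: 6 ethyl (1S,4R)-5,8,8-trimethyl-3-oxo-2-oxabicyclo[2.2.2]oct-5-ene-4-carboxylate
Conditions: Cu(OTf)2 (10 mol %), 2,2′-(propane-2,2-diyl)bis[(4S)-4-tert-butyl-4,5-dihydrooxazole] ((S,S)-t-Bu-box, 11 mol %), 2,6-di-tert-butylpyridine (10 mol %), 4 Å molecular sieves, 5 (10 equiv, condensed in), CH2Cl2, sealed vessel, –20 °C to rt
Reagents that add atoms: none
Why: Proposed new method: chelation of the lactone and ester carbonyls of the pyranone by Cu(OTf)2/(S,S)-t-Bu-box lowers the diene LUMO, so that the nucleophilic CH2 end of isobutene bonds to the electron-poor pyranone C-6 (the C2–C3 bond of the target) while CMe2, the carbon that best carries positive charge, bonds to the enolate-like pyranone C-3 (the C1–C6 bond) in a concerted but strongly asynchronous inverse-electron-demand Diels–Alder reaction. The closest known reaction type is the enantioselective cycloaddition of 3-alkoxycarbonyl-2-pyranones with enol ethers, vinyl sulfides and indenes under the same kind of Cu(OTf)2–bis(oxazoline) catalysis, and isobutene is about as nucleophilic as a styrene. The six-membered carbocycle is closed by this intermolecular [4+2] cycloaddition, suprafacial on both partners; if the process is stepwise, the second bond forms by six-membered collapse of the malonate-type enolate onto the tertiary cation. Both bridgehead stereocentres are set together by the face of the flat pyranone that the ligand leaves open, and since isobutene carries two identical methyl groups on one carbon and two hydrogens on the other there is no endo/exo question, so facial selectivity alone fixes the later C3 configuration. The step needs regioselectivity (secured by the matched polarisation of both partners and by the 4-methyl group, which blocks attack at pyranone C-4), ring closure in preference to ene-type proton loss (secured by the rigid cisoid diene, which holds the second terminus next to the developing cation, and by the hindered pyridine, which removes adventitious acid that would oligomerise isobutene), and retention of the CO2 bridge (secured by working at or below room temperature).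

Step 4
Reactants: 6 ethyl (1S,4R)-5,8,8-trimethyl-3-oxo-2-oxabicyclo[2.2.2]oct-5-ene-4-carboxylate
Product: 8 ethyl (4S)-4-hydroxy-2,6,6-trimethylcyclohex-2-ene-1-carboxylate (both C1 epimers), via half acid 7 (not isolated)
Conditions: LiOH·H2O (1.1 equiv), THF–H2O, 0 °C; 1 M HCl to pH 3, extraction (EtOAc); Et3N (0.1 equiv), toluene, 90 °C
Reagents that add atoms: none
Why: hydroxide should open the E-configured bridged lactone faster than the ethyl ester (lactone saponification), and the resulting α-vinyl malonic half ester loses CO2 through its conjugated ester dienol on mild heating (malonic half-ester decarboxylation); the C1 centre formed on protonation is an inconsequential epimer mixture because it becomes sp2 in step 5, and the carbinol centre is not touched.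

Step 5
Reactants: 8 ethyl (4S)-4-hydroxy-2,6,6-trimethylcyclohex-2-ene-1-carboxylate
Product: 10 (4R)-4-hydroxy-2,6,6-trimethylcyclohex-1-ene-1-carbaldehyde, via hydroxy aldehyde 9 (not isolated)
Conditions: i-Bu2AlH (2.2 equiv), CH2Cl2, –78 °C; MeOH, then aq. potassium sodium tartrate; crude in MeOH, K2CO3 (0.3 equiv), 0 °C to rt
Reagents that add atoms: none
Why: low-temperature i-Bu2AlH reduction of the hindered α-branched ester should stop at the tetrahedral O–Al hemiacetal (partial ester reduction), and carbonate then moves the double bond into conjugation through the dienolate (the α- to β-cyclocitral isomerisation), which turns both C1 epimers into one tetrasubstituted enal without touching the carbinol centre.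

Step 6
Reactants: 10 (4R)-4-hydroxy-2,6,6-trimethylcyclohex-1-ene-1-carbaldehyde
Product: 11 (1R)-4-ethynyl-3,5,5-trimethylcyclohex-3-en-1-ol
Conditions: TMSCHN2 (2.4 equiv), n-BuLi (2.3 equiv), THF, –78 °C; then 10, –78 °C to rt
Reagents that add atoms: (trimethylsilyl)diazomethane, C[Si](C)(C)C=[N+]=[N-]
Why: Colvin rearrangement: lithiated (trimethylsilyl)diazomethane adds to the aldehyde, Peterson-type loss of lithium trimethylsilanolate gives the diazoalkene, and the alkylidene carbene formed on loss of N2 undergoes 1,2-hydrogen shift to the terminal enyne; the first equivalent of reagent only deprotonates the hydroxyl group.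

Step 7
Reactants: 11 (1R)-4-ethynyl-3,5,5-trimethylcyclohex-3-en-1-ol; 12 ethyl but-2-ynoate
Product: 13 ethyl (2E)-5-[(4R)-4-hydroxy-2,6,6-trimethylcyclohex-1-en-1-yl]-3-methylpent-2-en-4-ynoate
Conditions: Pd(OAc)2 (3 mol %), tris(2,6-dimethoxyphenyl)phosphine (3 mol %), 12 (1.2 equiv), toluene, rt
Reagents that add atoms: none
Why: Pd-catalysed cross-addition of a terminal alkyne to an ynoate (hydroalkynylation) delivers the alkynyl group to the β-carbon and hydrogen to the α-carbon on the same side, which fixes the E geometry of the new trisubstituted C9=C10 bond.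

Step 8
Reactants: 13 ethyl (2E)-5-[(4R)-4-hydroxy-2,6,6-trimethylcyclohex-1-en-1-yl]-3-methylpent-2-en-4-ynoate
Product: 14 (2E)-5-[(4R)-4-hydroxy-2,6,6-trimethylcyclohex-1-en-1-yl]-3-methylpent-2-en-4-yn-1-ol
Conditions: i-Bu2AlH (3.3 equiv), CH2Cl2, –78 to –20 °C; aq. potassium sodium tartrate
Reagents that add atoms: none
Why: 1,2-reduction of the conjugated ester to the allylic alcohol (ester reduction) should leave the enyne untouched at low temperature; one equivalent of hydride is consumed by the free hydroxyl group.

Step 9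
Reactants: 14 (2E)-5-[(4R)-4-hydroxy-2,6,6-trimethylcyclohex-1-en-1-yl]-3-methylpent-2-en-4-yn-1-ol
Product: 15 [(2E)-5-[(4R)-4-hydroxy-2,6,6-trimethylcyclohex-1-en-1-yl]-3-methylpent-2-en-4-yn-1-yl]triphenylphosphonium bromide
Conditions: PPh3·HBr (1.05 equiv), MeOH, rt, dark
Reagents that add atoms: triphenylphosphine hydrobromide, Br.c1ccc(cc1)P(c1ccccc1)c1ccccc1
Why: the primary allylic alcohol is converted into the allylic phosphonium salt (the standard Wittig salt formation of carotenoid chemistry), while the secondary homoallylic alcohol, which cannot ionise, is unaffected.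

Step 10
Reactants: 15 [(2E)-5-[(4R)-4-hydroxy-2,6,6-trimethylcyclohex-1-en-1-yl]-3-methylpent-2-en-4-yn-1-yl]triphenylphosphonium bromide; 16 (2E,4E,6E)-2,7-dimethylocta-2,4,6-trienedial
Product: 19 (2E,4E,6E,8E,10E)-13-[(4R)-4-hydroxy-2,6,6-trimethylcyclohex-1-en-1-yl]-2,7,11-trimethyltrideca-2,4,6,8,10-pentaen-12-ynal, via C15 ylide 17 (not isolated), via 11Z isomer 18 (not isolated)
Conditions: 16 (3 equiv), NaOMe (1.1 equiv), CH2Cl2–MeOH, –10 °C to rt, argon, dim light; then n-heptane, 80 °C
Reagents that add atoms: none
Why: Wittig olefination of the semistabilised allylic ylide with an excess of the symmetrical dialdehyde should give mono-condensation at C11=C12, and the 11Z portion is isomerised thermally to the less hindered all-E polyene.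

Step 11
Reactants: 19 (2E,4E,6E,8E,10E)-13-[(4R)-4-hydroxy-2,6,6-trimethylcyclohex-1-en-1-yl]-2,7,11-trimethyltrideca-2,4,6,8,10-pentaen-12-ynal; 20 (1,3-dioxolan-2-ylmethyl)triphenylphosphonium bromide
Product: 23 (2E,4E,6E,8E,10E,12E)-15-[(4R)-4-hydroxy-2,6,6-trimethylcyclohex-1-en-1-yl]-4,9,13-trimethylpentadeca-2,4,6,8,10,12-hexaen-14-ynal, via dioxolanylmethyl ylide 21 (not isolated), via dioxolane acetal 22 (not isolated)
Conditions: 20 (1.5 equiv), KOt-Bu (1.4 equiv), THF, 0 °C; then 19, 0 °C to rt; then 1 M HCl, THF, rt; argon, dim light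
Reagents that add atoms: water, O
Why: Wittig two-carbon homologation with the dioxolanylmethyl ylide, followed by acid hydrolysis of the vinylogous acetal, during which the new C11′=C12′ bond should equilibrate to E in the conjugated enal.

Step 12
Reactants: 23 (2E,4E,6E,8E,10E,12E)-15-[(4R)-4-hydroxy-2,6,6-trimethylcyclohex-1-en-1-yl]-4,9,13-trimethylpentadeca-2,4,6,8,10,12-hexaen-14-ynal; 24 2-(triphenyl-λ5-phosphanylidene)propanal
Product: 25 (2E,4E,6E,8E,10E,12E,14E)-17-[(4R)-4-hydroxy-2,6,6-trimethylcyclohex-1-en-1-yl]-2,6,11,15-tetramethylheptadeca-2,4,6,8,10,12,14-heptaen-16-ynal (CNP0269043.1)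
Conditions: 24 (1.3 equiv), toluene, 60 °C, argon, dim light
Reagents that add atoms: none
Why: Wittig olefination with the stabilised formyl ylide is E-selective for the new trisubstituted C9′=C10′ bond and should stop after one addition, because the α-methyl enal formed is less electrophilic than the starting enal.

## Compound list

1 | diethyl 2-(propan-2-ylidene)propanedioate | CCOC(=O)C(=C(C)C)C(=O)OCC | starting material
2 | N,N-dimethylformamide dimethyl acetal | COC(OC)N(C)C | starting material
3 | diethyl 2-[(3E)-4-(dimethylamino)but-3-en-2-ylidene]propanedioate | CCOC(=O)C(C(=O)OCC)=C(C)/C=C/N(C)C | intermediate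
4 | ethyl 4-methyl-2-oxo-2H-pyran-3-carboxylate | CCOC(=O)C1=C(C)C=COC1=O | intermediate
5 | 2-methylpropene | CC(C)=C | starting material
6 | ethyl (1S,4R)-5,8,8-trimethyl-3-oxo-2-oxabicyclo[2.2.2]oct-5-ene-4-carboxylate | CC1=C[C@@H]2CC(C)(C)[C@@]1(C(=O)OCC)C(=O)O2 | intermediate
7 | (1S,4S)-1-(ethoxycarbonyl)-4-hydroxy-2,6,6-trimethylcyclohex-2-ene-1-carboxylic acid (not isolated) | CC1=C[C@@H](O)CC(C)(C)[C@@]1(C(=O)OCC)C(=O)O | intermediate
8 | ethyl (4S)-4-hydroxy-2,6,6-trimethylcyclohex-2-ene-1-carboxylate (C1 epimers) | CC1=C[C@@H](O)CC(C)(C)C1C(=O)OCC | intermediate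
9 | (4S)-4-hydroxy-2,6,6-trimethylcyclohex-2-ene-1-carbaldehyde (C1 epimers, cis epimer partly as bridged lactol; not isolated) | CC1=C[C@@H](O)CC(C)(C)C1C=O | intermediate
10 | (4R)-4-hydroxy-2,6,6-trimethylcyclohex-1-ene-1-carbaldehyde | CC1=C(C=O)C(C)(C)C[C@H](O)C1 | intermediate
11 | (1R)-4-ethynyl-3,5,5-trimethylcyclohex-3-en-1-ol | CC1=C(C#C)C(C)(C)C[C@H](O)C1 | intermediate
12 | ethyl but-2-ynoate | CC#CC(=O)OCC | starting material
13 | ethyl (2E)-5-[(4R)-4-hydroxy-2,6,6-trimethylcyclohex-1-en-1-yl]-3-methylpent-2-en-4-ynoate | CC1=C(C#C/C(C)=C/C(=O)OCC)C(C)(C)C[C@H](O)C1 | intermediate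
14 | (2E)-5-[(4R)-4-hydroxy-2,6,6-trimethylcyclohex-1-en-1-yl]-3-methylpent-2-en-4-yn-1-ol | CC1=C(C#C/C(C)=C/CO)C(C)(C)C[C@H](O)C1 | intermediate
15 | [(2E)-5-[(4R)-4-hydroxy-2,6,6-trimethylcyclohex-1-en-1-yl]-3-methylpent-2-en-4-yn-1-yl]triphenylphosphonium bromide | CC1=C(C#C/C(C)=C/C[P+](c2ccccc2)(c2ccccc2)c2ccccc2)C(C)(C)C[C@H](O)C1.[Br-] | intermediate
16 | (2E,4E,6E)-2,7-dimethylocta-2,4,6-trienedial | O=C/C(C)=C/C=C/C=C(C)/C=O | starting material
17 | [(2E)-5-[(4R)-4-hydroxy-2,6,6-trimethylcyclohex-1-en-1-yl]-3-methylpent-2-en-4-yn-1-ylidene]triphenyl-λ5-phosphane (not isolated) | CC1=C(C#C/C(C)=C/C=P(c2ccccc2)(c2ccccc2)c2ccccc2)C(C)(C)C[C@H](O)C1 | intermediate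
18 | (2E,4E,6E,8Z,10E)-isomer of 19, the 11Z isomer in carotenoid numbering (not isolated) | CC1=C(C#C/C(C)=C/C=C\C(C)=C\C=C\C=C(C)\C=O)C(C)(C)C[C@H](O)C1 | intermediate
19 | (2E,4E,6E,8E,10E)-13-[(4R)-4-hydroxy-2,6,6-trimethylcyclohex-1-en-1-yl]-2,7,11-trimethyltrideca-2,4,6,8,10-pentaen-12-ynal | CC1=C(C#C/C(C)=C/C=C/C(C)=C/C=C/C=C(C)/C=O)C(C)(C)C[C@H](O)C1 | intermediate
20 | (1,3-dioxolan-2-ylmethyl)triphenylphosphonium bromide | [Br-].C1COC(C[P+](c2ccccc2)(c2ccccc2)c2ccccc2)O1 | starting material
21 | (1,3-dioxolan-2-ylmethylidene)triphenyl-λ5-phosphane (not isolated) | C1COC(C=P(c2ccccc2)(c2ccccc2)c2ccccc2)O1 | intermediate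
22 | ethylene acetal of 23 (2-substituted 1,3-dioxolane, E/Z mixture at the new C11′=C12′ bond; not isolated) | CC1=C(C#C/C(C)=C/C=C/C(C)=C/C=C/C=C(C)/C=CC2OCCO2)C(C)(C)C[C@H](O)C1 | intermediate
23 | (2E,4E,6E,8E,10E,12E)-15-[(4R)-4-hydroxy-2,6,6-trimethylcyclohex-1-en-1-yl]-4,9,13-trimethylpentadeca-2,4,6,8,10,12-hexaen-14-ynal | CC1=C(C#C/C(C)=C/C=C/C(C)=C/C=C/C=C(C)/C=C/C=O)C(C)(C)C[C@H](O)C1 | intermediate
24 | 2-(triphenyl-λ5-phosphanylidene)propanal | CC(C=O)=P(c1ccccc1)(c1ccccc1)c1ccccc1 | starting material
25 | (2E,4E,6E,8E,10E,12E,14E)-17-[(4R)-4-hydroxy-2,6,6-trimethylcyclohex-1-en-1-yl]-2,6,11,15-tetramethylheptadeca-2,4,6,8,10,12,14-heptaen-16-ynal | CC1=C(C#C/C(C)=C/C=C/C(C)=C/C=C/C=C(C)/C=C/C=C(\C)C=O)C(C)(C)C[C@H](O)C1 | target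

## Step count and risks

Total step count: 12. Longest linear sequence: 12 steps (1 to 25).

Steps most likely to fail:

1. Step 3. The Lewis-acid-bound pyranone may not engage an alkene as weakly nucleophilic as isobutene. The polar transition state may lose a proton (ene-type conjugate addition) instead of closing the second bond between two fully substituted carbons. Isobutene may oligomerise, or facial selectivity may be poor. Fallback: it sets out from 4 and 5. Uncatalysed cycloaddition under high pressure (about 12 kbar, CH2Cl2, 40 °C) is the known way to obtain bridged 2-pyranone adducts of weakly activated alkenes without loss of CO2, and should give the racemic adduct F1. Its enantiomers are separated by preparative chromatography on a chiral stationary phase; the (1S,4R)-enantiomer is 6, where the route is rejoined.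

2. Step 5. The tetrahedral intermediate may be over-reduced to the diol, the double-bond migration may stay incomplete, or the base may cause loss of the hydroxyl group by vinylogous E1cB elimination. Fallback: it sets out from 8. Silylation (TBSCl, imidazole, DMF) should give the silyl ether F2, and full reduction (LiAlH4, Et2O, 0 °C) the primary alcohol F3. Dess–Martin oxidation then gives the β,γ-unsaturated aldehyde F4, which is conjugated without isolation with DBU (CH2Cl2, rt) to the protected enal F5. Desilylation (HF·pyridine, THF) returns to the route at 10.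

3. Step 10. Double condensation on the dialdehyde may compete, and the 9E geometry may erode during the thermal Z-to-E isomerisation that the semistabilised ylide makes necessary (7,8-didehydro polyenes isomerise easily at C9). Fallback: it sets out from 14. Direct conversion of the allylic alcohol with P(OEt)3 and ZnI2 (toluene, 100 °C) should give the allylic phosphonate F6. Horner–Wadsworth–Emmons reaction of its anion (KOt-Bu, 2.1 equiv, THF, –30 °C) with an excess of 16 is E-selective, needs no isomerisation, and returns to the route at 19.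

## Further compounds

F1 | step 3 | racemic ethyl (1S*,4R*)-5,8,8-trimethyl-3-oxo-2-oxabicyclo[2.2.2]oct-5-ene-4-carboxylate | CC1=CC2CC(C)(C)C1(C(=O)OCC)C(=O)O2
F2 | step 5 | ethyl (4S)-4-[(tert-butyldimethylsilyl)oxy]-2,6,6-trimethylcyclohex-2-ene-1-carboxylate (C1 epimers) | CC1=C[C@@H](O[Si](C)(C)C(C)(C)C)CC(C)(C)C1C(=O)OCC
F3 | step 5 | [(4S)-4-[(tert-butyldimethylsilyl)oxy]-2,6,6-trimethylcyclohex-2-en-1-yl]methanol (C1 epimers) | CC1=C[C@@H](O[Si](C)(C)C(C)(C)C)CC(C)(C)C1CO
F4 | step 5 | (4S)-4-[(tert-butyldimethylsilyl)oxy]-2,6,6-trimethylcyclohex-2-ene-1-carbaldehyde (C1 epimers) | CC1=C[C@@H](O[Si](C)(C)C(C)(C)C)CC(C)(C)C1C=O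
F5 | step 5 | (4R)-4-[(tert-butyldimethylsilyl)oxy]-2,6,6-trimethylcyclohex-1-ene-1-carbaldehyde | CC1=C(C=O)C(C)(C)C[C@H](O[Si](C)(C)C(C)(C)C)C1
F6 | step 10 | diethyl [(2E)-5-[(4R)-4-hydroxy-2,6,6-trimethylcyclohex-1-en-1-yl]-3-methylpent-2-en-4-yn-1-yl]phosphonate | CC1=C(C#C/C(C)=C/CP(=O)(OCC)OCC)C(C)(C)C[C@H](O)C1
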